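## Retrosynthetic overview
1. The target is the C5–C6 saturated form of an (R)-configured p-quinone methyl/aryl monoketal. Disconnecting C5–H and C6–H gives a chemoselective 1,4-reduction of the cross-conjugated dienone, in which C6 follows from C4.
2. The dienone is disconnected at C4–OAr to an oxidative O–C homocoupling of two molecules of 2-allyl-4,5-dimethoxyphenol under a chiral iodoarene catalyst. This is the new step and it sets C4.
3. The allyl–ring bond of the phenol comes from the key skeletal step: an alkoxide-driven 1,2-allyl shift (C1 to C6) in the allylmagnesium adduct of 3,4,4-trimethoxycyclohexa-2,5-dienone, with rearomatisation.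
4. The quinone monoketal comes from 3-methoxyphenol by double PhI(OAc)2/MeOH oxidation, and 3-methoxyphenol comes from resorcinol by mono-O-methylation.
5. No ring is built, because both six-membered rings are resorcinol rings. Each is dearomatised in step 2 and rearomatised by the shift in step 3, and one of the two (ring B) is dearomatised again in step 4.

Assumption: the (R,R)-iodoarene is written for step 4. If it favours the wrong ketal configuration, its equally available (S,S)-enantiomer is used and nothing else changes.

## Route

Step 1
Reactants: 1 resorcinol
Product: 2 3-methoxyphenol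
Conditions: Me2SO4 (1.0 equiv), NaOH (aq), n-Bu4NBr (cat.), toluene, 80 °C
Reagents that add atoms: dimethyl sulfate, COS(=O)(=O)OC
Why: Williamson-type phenol O-methylation under phase transfer with one equivalent of electrophile stops mainly at the monoether, and unreacted 1 and the neutral diether are removed by extraction.

Step 2
Reactants: 2 3-methoxyphenol
Product: 4 3,4,4-trimethoxycyclohexa-2,5-dien-1-one, via 3,4-dimethoxyphenol 3 (not isolated)
Conditions: PhI(OAc)2 (2.1 equiv), MeOH, 0 °C to 23 °C
Reagents that add atoms: methanol, CO
Why: In this hypervalent-iodine phenol-to-quinone-monoketal oxidation the first equivalent methoxylates the free para position to give 3, which is more electron-rich than 2 and is oxidised at once at its methoxy-bearing para carbon to the dimethyl ketal, so no stereocentre is formed.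

Step 3 (key skeletal step)
Reactants: 4 3,4,4-trimethoxycyclohexa-2,5-dien-1-one; 5 allylmagnesium bromide
Product: 8 2-allyl-4,5-dimethoxyphenol, via magnesium alkoxide 6 (not isolated), via allyl-shifted dienone 7 (not isolated)
Conditions: 5 (1.05 equiv, Et2O), CH2Cl2, −78 °C; then MgBr2·OEt2 (2 equiv), −78 °C to 23 °C; 1 M HCl work-up
Reagents that add atoms: none
Why: The allyl Grignard adds 1,2 to the only carbonyl, and because the oxygen stays a magnesium alkoxide (not a leaving group, which shuts off Stork–Danheiser-type ionisation at C1) MgBr2 ionises the bis-allylic ketal instead and the alkoxide pushes the allyl group from C1 to the unhindered cation terminus C6 in a semipinacol-type 1,2-shift (the quinol variant of the dienone–phenol rearrangement), after which 7 tautomerises irreversibly to the phenol and no stereocentre survives.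

Step 4
Reactants: 8 2-allyl-4,5-dimethoxyphenol (two molecules, one oxidised and one acting as O-nucleophile)
Product: 9 (4R)-2-allyl-4-(2-allyl-4,5-dimethoxyphenoxy)-4,5-dimethoxycyclohexa-2,5-dien-1-one
Conditions: (R,R)-2,2'-[(2-iodo-1,3-phenylene)bis(oxy)]bis[N-(2,4,6-trimethylphenyl)propanamide] (10 mol %), mCPBA (0.5 equiv relative to 8, syringe pump), 4 Å MS, CH2Cl2, −20 °C
Reagents that add atoms: none
Why: Proposed new method: enantioselective intermolecular aryloxylative dearomatisation, in which mCPBA converts the C2-symmetric iodoarene into its trivalent-iodine form, one molecule of 8 binds to iodine through its phenol oxygen, the two hydrogen-bonded lactamide arms fold over one face of the bound ring, and a second molecule of 8 (held and deprotonated by the carboxylate ligand) attacks the methoxy-stabilised para carbon C4 through oxygen from the open face as the iodoarene departs, forming the C4–OAr bond and setting (R) at the mixed ketal carbon; the closest known reaction types are the PhI(OAc)2/ROH quinone-monoketal synthesis, the chiral-iodoarene-catalysed Kita spirolactonisation and the para-hydroxylative dearomatisation to p-quinols, whereas a phenol as external O-nucleophile creating a stereogenic ketal carbon has not been shown.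

Step 5
Reactants: 9 (4R)-2-allyl-4-(2-allyl-4,5-dimethoxyphenoxy)-4,5-dimethoxycyclohexa-2,5-dien-1-one
Product: 11 (4R,6R)-6-allyl-4-(2-allyl-4,5-dimethoxyphenoxy)-3,4-dimethoxycyclohex-2-en-1-one (target), via C6 epimer 10 (not isolated)
Conditions: Cu(OAc)2·H2O (5 mol %), 1,2-(Ph2P)2C6H4 (5 mol %), (MeO)2MeSiH (1.2 equiv), t-BuOH (1.5 equiv), toluene, 0 °C; then 1,8-diazabicyclo[5.4.0]undec-7-ene (0.2 equiv), 23 °C
Reagents that add atoms: none
Why: Stryker-type copper hydride 1,4-reduction touches only the allyl-bearing enone C=C (the other ring C=C is a deactivated vinylogous ester and the terminal alkenes are unactivated), C6 is set by axial protonation of the half-chair enolate whose better sigma-acceptor OAr sits pseudoaxial, and base equilibration funnels epimer 10 to the more stable isomer with equatorial allyl trans to OAr and cis to OMe, with residual 10 separated and re-equilibrated.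

## Compound list
1 | resorcinol (benzene-1,3-diol) | Oc1cccc(O)c1 | starting material
2 | 3-methoxyphenol | COc1cccc(O)c1 | intermediate
3 | 3,4-dimethoxyphenol | COc1ccc(O)cc1OC | intermediate
4 | 3,4,4-trimethoxycyclohexa-2,5-dien-1-one | COC1=CC(=O)C=CC1(OC)OC | intermediate
5 | allylmagnesium bromide | C=CC[Mg]Br | starting material
6 | bromomagnesium 1-allyl-3,4,4-trimethoxycyclohexa-2,5-dien-1-olate (racemic) | C=CCC1(O[Mg]Br)C=CC(OC)(OC)C(OC)=C1 | intermediate
7 | 6-allyl-3,4-dimethoxycyclohexa-2,4-dien-1-one (racemic keto tautomer of 8) | C=CCC1C=C(OC)C(OC)=CC1=O | intermediate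
8 | 2-allyl-4,5-dimethoxyphenol | C=CCc1cc(OC)c(OC)cc1O | intermediate
9 | (4R)-2-allyl-4-(2-allyl-4,5-dimethoxyphenoxy)-4,5-dimethoxycyclohexa-2,5-dien-1-one | C=CCc1cc(OC)c(OC)cc1O[C@]1(OC)C=C(CC=C)C(=O)C=C1OC | intermediate
10 | (4R,6S)-6-allyl-4-(2-allyl-4,5-dimethoxyphenoxy)-3,4-dimethoxycyclohex-2-en-1-one | C=CCc1cc(OC)c(OC)cc1O[C@]1(OC)C[C@H](CC=C)C(=O)C=C1OC | intermediate
11 | (4R,6R)-6-allyl-4-(2-allyl-4,5-dimethoxyphenoxy)-3,4-dimethoxycyclohex-2-en-1-one | C=CCc1cc(OC)c(OC)cc1O[C@]1(OC)C[C@@H](CC=C)C(=O)C=C1OC | target

## Step count and risks
Total step count: 5. Longest linear sequence: 5 (1 → 2 → 4 → 8 → 9 → 11).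

**Step 4 (the proposed new step).**
- Risks: C–C instead of O–C coupling, capture of the activated ring by water or carboxylate, and low enantioselectivity.
- Fallback (known chemistry): it sets out from 8. Compound 8 is oxidised with the achiral reagent PhI(OAc)2 (0.5 equiv, NaHCO3, CH2Cl2, −40 °C), which is the standard oxidative ketalisation of a 4-methoxyphenol by an added O–H nucleophile.
- This gives 9 as a racemate with its mirror image (4S)-2-allyl-4-(2-allyl-4,5-dimethoxyphenoxy)-4,5-dimethoxycyclohexa-2,5-dien-1-one F1.
- Preparative HPLC on a cellulose tris(3,5-dimethylphenylcarbamate) phase separates the two, and the route is rejoined at 9.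

**Step 3.**
- Risks: migration to C2 next to the methoxy group, ionisation at C1 if the alkoxide is protonated too early, demethylation of the oxocarbenium ion by bromide, and an anionic oxy-Cope pathway (kept slow by the magnesium counter-ion).
- Fallback: it sets out from 4. Zn/AcOH reduces 4 to 3 with loss of one ketal methoxy group.
- Allyl bromide/K2CO3 in acetone then gives 4-(allyloxy)-1,2-dimethoxybenzene F2.
- Heating F2 in N,N-diethylaniline at 200 °C (aromatic Claisen rearrangement to the less hindered ortho position) comes back to the route at 8.

**Step 5.**
- Risks: 1,2-reduction or electron transfer with aromatisation back to 8, and only a modest C6 ratio after equilibration.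
- Fallback: it sets out from 9 and comes back at 11. A panel of ene-reductases of the old yellow enzyme family is screened with NADP+, glucose and glucose dehydrogenase in pH 7 phosphate buffer/10 % DMSO at 30 °C.
- The enzyme delivers flavin hydride to the β-carbon and a tyrosine proton to the opposite face of the allyl-bearing carbon, so C6 is fixed by the enzyme instead of by the substrate. No compound outside the list is made (none F0).

## Further compounds
F1 | step 4 | (4S)-2-allyl-4-(2-allyl-4,5-dimethoxyphenoxy)-4,5-dimethoxycyclohexa-2,5-dien-1-one | C=CCc1cc(OC)c(OC)cc1O[C@@]1(OC)C=C(CC=C)C(=O)C=C1OC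
F2 | step 3 | 4-(allyloxy)-1,2-dimethoxybenzene | C=CCOc1ccc(OC)c(OC)c1
F0 | step 5 | none | none
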